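**Plan**
- Cuts: in ring D the O2'–C(CH3)2 bond together with C3'–CH=, and on ring A the C6–CH2 (prenyl) bond, all traced back to one bis-ether (O5–C(CH3)2CH=CH2 and O2'–C(CH3)2C≡CH); then the C4 and C2/C3 hydrogens, back to an isoflavone; then C3–C1', back to a 3-iodochromone and a ring-B arylboronate.
- Enabling feature: ring D is a 2H-pyran, the valence tautomer of the 1-oxatriene O2'=C2'–C3'=CH–CH=C(CH3)2, so its O–C(CH3)2 bond can be made last by an oxa-6π closure. O2' and O5 each have only one unsubstituted ortho carbon (C3' and C6), so both aryl-ether sigmatropic shifts can only go where the target needs them.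
- Forward: pyranone ring C (iodochromone) → Suzuki coupling to ring B → reduction of ring C to the chroman → O2' propargyl ether, O5 reverse-prenyl ether → one thermal step moves the prenyl to C6 and closes ring D → O5 methylation, O4' desilylation.
- Stereochemistry: C3 is the only stereocentre. It is set as (R) by ruthenium-catalysed asymmetric transfer hydrogenation of the isoflavone with dynamic kinetic resolution (cis-(3R,4R)-4-ol) and is kept when the C4 oxygen is removed.
- Helpers, all removed later: the C4 oxygen, MOM on O5, TIPS on O4' (blocks the second phenol that could close a pyran).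

Key step: step 12

Remark: silylation of 4-bromobenzene-1,3-diol is taken to occur at the hydroxyl para to bromine (the one without an ortho substituent), and 3-chloro-3-methylbut-1-yne and tert-butyl (2-methylbut-3-en-2-yl) carbonate are taken as purchasable reagents.

**Step 1**
Reactants: 1 1-(2,6-dihydroxy-4-methoxyphenyl)ethan-1-one
Product: 2 1-[2-hydroxy-4-methoxy-6-(methoxymethoxy)phenyl]ethan-1-one
Conditions: MOMCl (1.1 equiv), i-Pr2NEt, CH2Cl2, 0 °C
Reagents that add atoms: chloromethyl methyl ether, COCCl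
Why: O-alkylation of one of two equivalent phenols should stop at the mono-ether because the remaining hydroxyl is locked in a hydrogen bond to the ketone.

**Step 2**
Reactants: 2 1-[2-hydroxy-4-methoxy-6-(methoxymethoxy)phenyl]ethan-1-one
Product: 3 (E)-3-(dimethylamino)-1-[2-hydroxy-4-methoxy-6-(methoxymethoxy)phenyl]prop-2-en-1-one
Conditions: Me2NCH(OMe)2, toluene, 90 °C
Reagents that add atoms: N,N-dimethylformamide dimethyl acetal, CN(C)C(OC)OC
Why: Condensation of the methyl ketone with the amide acetal should give the enaminone, the standard precursor of 3-halochromones.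

**Step 3**
Reactants: 3 (E)-3-(dimethylamino)-1-[2-hydroxy-4-methoxy-6-(methoxymethoxy)phenyl]prop-2-en-1-one
Product: 4 3-iodo-7-methoxy-5-(methoxymethoxy)-4H-chromen-4-one
Conditions: I2, pyridine, CHCl3, rt
Reagents that add atoms: iodine, II
Why: Iodination at the enaminone α-carbon, addition of the chelated phenol to the iminium carbon and loss of dimethylamine should close the pyranone (iodine-induced enaminone cyclisation), with pyridine buffering the acid so the MOM ether survives.

**Step 4**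
Reactants: 5 4-bromobenzene-1,3-diol
Product: 6 2-bromo-5-[(triisopropylsilyl)oxy]phenol
Conditions: TIPSCl (1.0 equiv), imidazole, DMF, 0 °C
Reagents that add atoms: chlorotriisopropylsilane, CC(C)[Si](Cl)(C(C)C)C(C)C
Why: The bulky silyl chloride should silylate the unhindered hydroxyl para to bromine and leave the hydroxyl ortho to bromine free.

**Step 5**
Reactants: 6 2-bromo-5-[(triisopropylsilyl)oxy]phenol
Product: 7 2-(4,4,5,5-tetramethyl-1,3,2-dioxaborolan-2-yl)-5-[(triisopropylsilyl)oxy]phenol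
Conditions: B2pin2, Pd(dppf)Cl2 (3 mol%), KOAc, 1,4-dioxane, 90 °C
Reagents that add atoms: bis(pinacolato)diboron, CC1(C)OB(OC1(C)C)B1OC(C)(C)C(C)(C)O1
Why: Miyaura borylation of the aryl bromide under acetate base should tolerate the free phenol and the aryl silyl ether.

**Step 6**
Reactants: 4 3-iodo-7-methoxy-5-(methoxymethoxy)-4H-chromen-4-one; 7 2-(4,4,5,5-tetramethyl-1,3,2-dioxaborolan-2-yl)-5-[(triisopropylsilyl)oxy]phenol
Product: 8 3-{2-hydroxy-4-[(triisopropylsilyl)oxy]phenyl}-7-methoxy-5-(methoxymethoxy)-4H-chromen-4-one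
Conditions: Pd(dppf)Cl2 (5 mol%), K3PO4, 1,4-dioxane/H2O, 70 °C
Reagents that add atoms: none
Why: Suzuki–Miyaura coupling of the electron-poor 3-iodochromone with the arylboronate should form the C3–C1' bond of the isoflavone.

**Step 7**
Reactants: 8 3-{2-hydroxy-4-[(triisopropylsilyl)oxy]phenyl}-7-methoxy-5-(methoxymethoxy)-4H-chromen-4-one
Product: 10 (3R,4R)-3-{2-hydroxy-4-[(triisopropylsilyl)oxy]phenyl}-7-methoxy-5-(methoxymethoxy)chroman-4-ol, via isoflavanone 9 (not isolated)
Conditions: RuCl[(R,R)-TsDPEN](p-cymene) (2 mol%), HCO2H/Et3N (5:2), EtOAc, 40 °C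
Reagents that add atoms: none
Why: In this Noyori-type asymmetric transfer hydrogenation the ruthenium hydride should first reduce the C2=C3 bond in a 1,4 sense, the isoflavanone then racemises at C3 through its enol in the amine medium, and the (R,R)-catalyst should reduce the (3R)-ketone faster, from the face opposite the 3-aryl group (dynamic kinetic resolution), which sets C3 as (R) in the cis-(3R,4R)-alcohol.

**Step 8**
Reactants: 10 (3R,4R)-3-{2-hydroxy-4-[(triisopropylsilyl)oxy]phenyl}-7-methoxy-5-(methoxymethoxy)chroman-4-ol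
Product: 11 2-[(3R)-7-methoxy-5-(methoxymethoxy)chroman-3-yl]-5-[(triisopropylsilyl)oxy]phenol
Conditions: H2 (3 atm), 10% Pd/C, EtOH/AcOH (20:1), rt
Reagents that add atoms: none
Why: Hydrogenolysis of the benzylic C4–O bond, activated by the ortho- and para-oxygens of ring A, should remove the helper oxygen without touching C3 (a C4–O bond to O2', should the phenol add there first, is cleaved in the same way).

**Step 9**
Reactants: 11 2-[(3R)-7-methoxy-5-(methoxymethoxy)chroman-3-yl]-5-[(triisopropylsilyl)oxy]phenol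
Product: 12 triisopropyl{4-[(3R)-7-methoxy-5-(methoxymethoxy)chroman-3-yl]-3-[(2-methylbut-3-yn-2-yl)oxy]phenoxy}silane
Conditions: 3-chloro-3-methylbut-1-yne, DBU, CuCl2 (1 mol%), MeCN, 0 °C to rt
Reagents that add atoms: 3-chloro-3-methylbut-1-yne, CC(C)(Cl)C#C
Why: Copper-catalysed O-alkylation of the only free phenol with the tertiary propargylic chloride (through a copper allenylidene, so that elimination is not an issue) should give the aryl 1,1-dimethylpropargyl ether.

**Step 10**
Reactants: 12 triisopropyl{4-[(3R)-7-methoxy-5-(methoxymethoxy)chroman-3-yl]-3-[(2-methylbut-3-yn-2-yl)oxy]phenoxy}silane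
Product: 13 (3R)-7-methoxy-3-{2-[(2-methylbut-3-yn-2-yl)oxy]-4-[(triisopropylsilyl)oxy]phenyl}chroman-5-ol
Conditions: HCl (1.25 M in MeOH), THF, rt
Reagents that add atoms: none
Why: Acid-catalysed acetal exchange should free O5, while the aryl silyl ether and the tertiary propargyl ether (whose ionisation would give an alkynyl-destabilised cation) should survive the short exposure.

**Step 11**
Reactants: 13 (3R)-7-methoxy-3-{2-[(2-methylbut-3-yn-2-yl)oxy]-4-[(triisopropylsilyl)oxy]phenyl}chroman-5-ol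
Product: 14 triisopropyl{4-[(3R)-7-methoxy-5-[(2-methylbut-3-en-2-yl)oxy]chroman-3-yl]-3-[(2-methylbut-3-yn-2-yl)oxy]phenoxy}silane
Conditions: tert-butyl (2-methylbut-3-en-2-yl) carbonate, Pd(PPh3)4 (2 mol%), THF, 0 °C
Reagents that add atoms: tert-butyl (2-methylbut-3-en-2-yl) carbonate, CC(C)(C)OC(=O)OC(C)(C)C=C
Why: In this Tsuji–Trost O-allylation the 1,1-dimethyl-π-allylpalladium cation should be attacked by the phenoxide at its more substituted terminus under kinetic control at low temperature, giving the reverse-prenyl ether.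

**Step 12**
Reactants: 14 triisopropyl{4-[(3R)-7-methoxy-5-[(2-methylbut-3-en-2-yl)oxy]chroman-3-yl]-3-[(2-methylbut-3-yn-2-yl)oxy]phenoxy}silane
Product: 17 (3R)-3-{2,2-dimethyl-5-[(triisopropylsilyl)oxy]-2H-chromen-8-yl}-7-methoxy-6-(3-methylbut-2-en-1-yl)chroman-5-ol, via allenyl phenol 15 (not isolated), via ortho-quinone methide 16 (not isolated)
Conditions: PhNEt2, 180 °C, sealed tube, Ar
Reagents that add atoms: none
Why: Two thermal pericyclic cascades should run side by side: on ring A the aryl 1,1-dimethylallyl ether undergoes an aromatic Claisen [3,3] shift to C6 and the dienone enolises to the 6-prenyl-5-phenol, while on ring B the aryl 1,1-dimethylpropargyl ether undergoes a propargyl Claisen [3,3] shift to C3', the dienone enolises to allenyl phenol 15, a [1,5]-hydrogen shift from the 2'-OH to the central allene carbon gives the 1-oxatriene 16, and an oxa-6π electrocyclisation forms the O2'–C(CH3)2 bond. The closest known reaction types are the Claisen rearrangement of aryl reverse-prenyl ethers to ortho-prenylphenols and the thermal rearrangement of aryl 1,1-dimethylpropargyl ethers to 2,2-dimethyl-2H-chromenes. The only ring closed is the 2H-pyran (ring D), by thermal disrotatory 6π electrocyclic closure of the oxatriene, driven by rearomatisation of ring B. No new stereocentre arises (the pyran carbon carries two methyl groups and the sp3 carbons of the dienones vanish on enolisation), and C3 takes no part and should keep its (R) configuration. The regioselectivity needed at both ethers is secured by the substrate: O5 has C6 as its only unsubstituted ortho carbon (C4a is the ring fusion), O2' has only C3' (C1' carries ring C), and because O4' is silylated only O2' can deliver the hydrogen and close the pyran. The chemoselectivity between the two C5 units lies in their oxidation level, the allyl ether ending as the open prenyl group and the propargyl ether as the chromene.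

**Step 13**
Reactants: 17 (3R)-3-{2,2-dimethyl-5-[(triisopropylsilyl)oxy]-2H-chromen-8-yl}-7-methoxy-6-(3-methylbut-2-en-1-yl)chroman-5-ol
Product: 18 ({8-[(3R)-5,7-dimethoxy-6-(3-methylbut-2-en-1-yl)chroman-3-yl]-2,2-dimethyl-2H-chromen-5-yl}oxy)triisopropylsilane
Conditions: MeI, K2CO3, acetone, 50 °C
Reagents that add atoms: iodomethane, CI
Why: Williamson methylation of the only free phenol (O5) should proceed under anhydrous carbonate, which the aryl silyl ether tolerates.

**Step 14**
Reactants: 18 ({8-[(3R)-5,7-dimethoxy-6-(3-methylbut-2-en-1-yl)chroman-3-yl]-2,2-dimethyl-2H-chromen-5-yl}oxy)triisopropylsilane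
Product: 19 Kanzonol I (8-[(3R)-5,7-dimethoxy-6-(3-methylbut-2-en-1-yl)chroman-3-yl]-2,2-dimethyl-2H-chromen-5-ol)
Conditions: TBAF, AcOH, THF, 0 °C
Reagents that add atoms: none
Why: Fluoride should cleave the aryl silyl ether (strong Si–F bond) under buffered conditions that leave the chromene and prenyl alkenes alone.

**Compound list**
1 | 1-(2,6-dihydroxy-4-methoxyphenyl)ethan-1-one | CC(=O)c1c(O)cc(OC)cc1O | starting material
2 | 1-[2-hydroxy-4-methoxy-6-(methoxymethoxy)phenyl]ethan-1-one | CC(=O)c1c(O)cc(OC)cc1OCOC | intermediate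
3 | (E)-3-(dimethylamino)-1-[2-hydroxy-4-methoxy-6-(methoxymethoxy)phenyl]prop-2-en-1-one | CN(C)/C=C/C(=O)c1c(O)cc(OC)cc1OCOC | intermediate
4 | 3-iodo-7-methoxy-5-(methoxymethoxy)-4H-chromen-4-one | COCOc1cc(OC)cc2occ(I)c(=O)c12 | intermediate
5 | 4-bromobenzene-1,3-diol | Oc1ccc(Br)c(O)c1 | starting material
6 | 2-bromo-5-[(triisopropylsilyl)oxy]phenol | Oc1cc(O[Si](C(C)C)(C(C)C)C(C)C)ccc1Br | intermediate
7 | 2-(4,4,5,5-tetramethyl-1,3,2-dioxaborolan-2-yl)-5-[(triisopropylsilyl)oxy]phenol | Oc1cc(O[Si](C(C)C)(C(C)C)C(C)C)ccc1B1OC(C)(C)C(C)(C)O1 | intermediate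
8 | 3-{2-hydroxy-4-[(triisopropylsilyl)oxy]phenyl}-7-methoxy-5-(methoxymethoxy)-4H-chromen-4-one | COCOc1cc(OC)cc2occ(-c3ccc(O[Si](C(C)C)(C(C)C)C(C)C)cc3O)c(=O)c12 | intermediate
9 | 3-{2-hydroxy-4-[(triisopropylsilyl)oxy]phenyl}-7-methoxy-5-(methoxymethoxy)chroman-4-one (C3 epimerising in the flask) | COCOc1cc(OC)cc2OCC(c3ccc(O[Si](C(C)C)(C(C)C)C(C)C)cc3O)C(=O)c12 | intermediate
10 | (3R,4R)-3-{2-hydroxy-4-[(triisopropylsilyl)oxy]phenyl}-7-methoxy-5-(methoxymethoxy)chroman-4-ol | COCOc1cc(OC)cc2OC[C@@H](c3ccc(O[Si](C(C)C)(C(C)C)C(C)C)cc3O)[C@@H](O)c12 | intermediate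
11 | 2-[(3R)-7-methoxy-5-(methoxymethoxy)chroman-3-yl]-5-[(triisopropylsilyl)oxy]phenol | COCOc1cc(OC)cc2OC[C@@H](c3ccc(O[Si](C(C)C)(C(C)C)C(C)C)cc3O)Cc12 | intermediate
12 | triisopropyl{4-[(3R)-7-methoxy-5-(methoxymethoxy)chroman-3-yl]-3-[(2-methylbut-3-yn-2-yl)oxy]phenoxy}silane | COCOc1cc(OC)cc2OC[C@@H](c3ccc(O[Si](C(C)C)(C(C)C)C(C)C)cc3OC(C)(C)C#C)Cc12 | intermediate
13 | (3R)-7-methoxy-3-{2-[(2-methylbut-3-yn-2-yl)oxy]-4-[(triisopropylsilyl)oxy]phenyl}chroman-5-ol | Oc1cc(OC)cc2OC[C@@H](c3ccc(O[Si](C(C)C)(C(C)C)C(C)C)cc3OC(C)(C)C#C)Cc12 | intermediate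
14 | triisopropyl{4-[(3R)-7-methoxy-5-[(2-methylbut-3-en-2-yl)oxy]chroman-3-yl]-3-[(2-methylbut-3-yn-2-yl)oxy]phenoxy}silane | C=CC(C)(C)Oc1cc(OC)cc2OC[C@@H](c3ccc(O[Si](C(C)C)(C(C)C)C(C)C)cc3OC(C)(C)C#C)Cc12 | intermediate
15 | (3R)-3-{2-hydroxy-3-(3-methylbuta-1,2-dien-1-yl)-4-[(triisopropylsilyl)oxy]phenyl}-7-methoxy-6-(3-methylbut-2-en-1-yl)chroman-5-ol | Oc1c(CC=C(C)C)c(OC)cc2OC[C@@H](c3ccc(O[Si](C(C)C)(C(C)C)C(C)C)c(C=C=C(C)C)c3O)Cc12 | intermediate
16 | 6-[(3R)-5-hydroxy-7-methoxy-6-(3-methylbut-2-en-1-yl)chroman-3-yl]-2-(3-methylbut-2-en-1-ylidene)-3-[(triisopropylsilyl)oxy]cyclohexa-3,5-dien-1-one | Oc1c(CC=C(C)C)c(OC)cc2OC[C@@H](C3=CC=C(O[Si](C(C)C)(C(C)C)C(C)C)C(=CC=C(C)C)C3=O)Cc12 | intermediate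
17 | (3R)-3-{2,2-dimethyl-5-[(triisopropylsilyl)oxy]-2H-chromen-8-yl}-7-methoxy-6-(3-methylbut-2-en-1-yl)chroman-5-ol | Oc1c(CC=C(C)C)c(OC)cc2OC[C@@H](c3ccc(O[Si](C(C)C)(C(C)C)C(C)C)c4c3OC(C)(C)C=C4)Cc12 | intermediate
18 | ({8-[(3R)-5,7-dimethoxy-6-(3-methylbut-2-en-1-yl)chroman-3-yl]-2,2-dimethyl-2H-chromen-5-yl}oxy)triisopropylsilane | COc1c(CC=C(C)C)c(OC)cc2OC[C@@H](c3ccc(O[Si](C(C)C)(C(C)C)C(C)C)c4c3OC(C)(C)C=C4)Cc12 | intermediate
19 | Kanzonol I (8-[(3R)-5,7-dimethoxy-6-(3-methylbut-2-en-1-yl)chroman-3-yl]-2,2-dimethyl-2H-chromen-5-ol) | COc1c(CC=C(C)C)c(OC)cc2OC[C@@H](c3ccc(O)c4c3OC(C)(C)C=C4)Cc12 | target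

**Step count and risks**
Total step count: 14. Longest linear sequence: 12 steps (steps 1–3, then 6–14); steps 4–5 make the ring-B boronate.

Steps most likely to fail:

1. Step 12. The tertiary allyl ether may fragment (loss of isoprene) before it rearranges, or the ring-B cascade may stall at the crowded C3', so that the two cascades cannot be driven to completion at one temperature. The fallback sets out from 11 and comes back at 17; it builds the pyran by carbonyl condensation and moves the prenyl group in a separate, catalysed step. Phenol 11 is heated with 1,1-diethoxy-3-methylbut-2-ene (3-picoline, xylene, 140 °C), which should condense at C3', the only free ortho carbon, and close the pyran through the same oxatriene to give triisopropyl({8-[(3R)-7-methoxy-5-(methoxymethoxy)chroman-3-yl]-2,2-dimethyl-2H-chromen-5-yl}oxy)silane F1. Methanolic HCl should then remove the MOM group to give (3R)-3-{2,2-dimethyl-5-[(triisopropylsilyl)oxy]-2H-chromen-8-yl}-7-methoxychroman-5-ol F2. O-Alkylation under the conditions of step 11 should give triisopropyl({8-[(3R)-7-methoxy-5-[(2-methylbut-3-en-2-yl)oxy]chroman-3-yl]-2,2-dimethyl-2H-chromen-5-yl}oxy)silane F3, and a Claisen rearrangement catalysed by Eu(fod)3 (CHCl3, 60 °C) should give 17.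

2. Step 7. The peri O5 substituent may slow the conjugate reduction, or the isoflavanone may equilibrate too slowly relative to its reduction, so that enantioselectivity erodes. The fallback sets out from 8 and comes back at 11; it gives up asymmetric catalysis for resolution. Exhaustive hydrogenation of 8 (H2, Pd/C, EtOH/AcOH, 50 °C) should give racemic 2-[7-methoxy-5-(methoxymethoxy)chroman-3-yl]-5-[(triisopropylsilyl)oxy]phenol F4. Preparative chromatography on a chiral stationary phase should then give 11, and 2-[(3S)-7-methoxy-5-(methoxymethoxy)chroman-3-yl]-5-[(triisopropylsilyl)oxy]phenol F5 is set aside.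

3. Step 11. Zerovalent palladium may re-ionise the kinetically formed tertiary ether and isomerise it to the linear prenyl ether, or the terminal alkyne may consume the catalyst. The fallback sets out from 13 and comes back at 14; it builds the vinyl group by olefination instead of allylic substitution. Alkylation of 13 with ethyl 2-bromo-2-methylpropanoate (K2CO3, butan-2-one, 80 °C) should give ethyl 2-({(3R)-7-methoxy-3-{2-[(2-methylbut-3-yn-2-yl)oxy]-4-[(triisopropylsilyl)oxy]phenyl}chroman-5-yl}oxy)-2-methylpropanoate F6. Reduction with DIBAL-H (CH2Cl2, −78 °C) should give 2-({(3R)-7-methoxy-3-{2-[(2-methylbut-3-yn-2-yl)oxy]-4-[(triisopropylsilyl)oxy]phenyl}chroman-5-yl}oxy)-2-methylpropanal F7, and Wittig methylenation (Ph3PCH3Br, KHMDS, THF, 0 °C) should give 14.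

**Further compounds**
F1 | step 12 | triisopropyl({8-[(3R)-7-methoxy-5-(methoxymethoxy)chroman-3-yl]-2,2-dimethyl-2H-chromen-5-yl}oxy)silane | COCOc1cc(OC)cc2OC[C@@H](c3ccc(O[Si](C(C)C)(C(C)C)C(C)C)c4c3OC(C)(C)C=C4)Cc12
F2 | step 12 | (3R)-3-{2,2-dimethyl-5-[(triisopropylsilyl)oxy]-2H-chromen-8-yl}-7-methoxychroman-5-ol | Oc1cc(OC)cc2OC[C@@H](c3ccc(O[Si](C(C)C)(C(C)C)C(C)C)c4c3OC(C)(C)C=C4)Cc12
F3 | step 12 | triisopropyl({8-[(3R)-7-methoxy-5-[(2-methylbut-3-en-2-yl)oxy]chroman-3-yl]-2,2-dimethyl-2H-chromen-5-yl}oxy)silane | C=CC(C)(C)Oc1cc(OC)cc2OC[C@@H](c3ccc(O[Si](C(C)C)(C(C)C)C(C)C)c4c3OC(C)(C)C=C4)Cc12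
F4 | step 7 | racemic 2-[7-methoxy-5-(methoxymethoxy)chroman-3-yl]-5-[(triisopropylsilyl)oxy]phenol | COCOc1cc(OC)cc2OCC(c3ccc(O[Si](C(C)C)(C(C)C)C(C)C)cc3O)Cc12
F5 | step 7 | 2-[(3S)-7-methoxy-5-(methoxymethoxy)chroman-3-yl]-5-[(triisopropylsilyl)oxy]phenol | COCOc1cc(OC)cc2OC[C@H](c3ccc(O[Si](C(C)C)(C(C)C)C(C)C)cc3O)Cc12
F6 | step 11 | ethyl 2-({(3R)-7-methoxy-3-{2-[(2-methylbut-3-yn-2-yl)oxy]-4-[(triisopropylsilyl)oxy]phenyl}chroman-5-yl}oxy)-2-methylpropanoate | CCOC(=O)C(C)(C)Oc1cc(OC)cc2OC[C@@H](c3ccc(O[Si](C(C)C)(C(C)C)C(C)C)cc3OC(C)(C)C#C)Cc12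
F7 | step 11 | 2-({(3R)-7-methoxy-3-{2-[(2-methylbut-3-yn-2-yl)oxy]-4-[(triisopropylsilyl)oxy]phenyl}chroman-5-yl}oxy)-2-methylpropanal | O=CC(C)(C)Oc1cc(OC)cc2OC[C@@H](c3ccc(O[Si](C(C)C)(C(C)C)C(C)C)cc3OC(C)(C)C#C)Cc12
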